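**Retrosynthetic overview**
- Target 18 comes from its bis-MOM ether 17 by acetal cleavage in the last step.
- 17 is cut at two bonds at once, C6–CH2 and C1–C(=O), back to chloroarene 10, 2-phenylethylmagnesium bromide 12 and methyl chloroformate 13. The feature used is the contiguous triad C6 (phenethyl) – C1 (CO2Me) – C2 (oxygen) on the hexasubstituted benzene ring: a C1≡C6 aryne flanked by the C2 oxygen takes the carbon nucleophile at C6 and the acyl group at C1.
- 10 comes from bis-MOM 5-chlororesorcinol 3 by two directed ortho-metalation/prenylation cycles, first between the two MOM ethers (C3 prenyl), then between chlorine and a MOM ether (C5 prenyl).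
- No ring is formed in the route; the benzene ring is carried through from 5-chlororesorcinol 1, and the target has no stereocentre.

Key step: step 5

Remark: locants C1–C6 are those of the benzoate ring of the target (C1 CO2Me, C2 OH, C3 prenyl, C4 OH, C5 prenyl, C6 CH2CH2Ph). The Grignard reagent is assumed to be prepared in house (step 4) and used as a titrated THF solution.

Step 1
Reactants: 1 5-chlororesorcinol; 2 chloromethyl methyl ether
Product: 3 1-chloro-3,5-bis(methoxymethoxy)benzene
Conditions: MOMCl (2.5 equiv), i-Pr2NEt (3 equiv), CH2Cl2, 0 °C to rt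
Reagents that add atoms: chloromethyl methyl ether, COCCl
Why: Base-mediated O-alkylation of both phenols by the reactive α-chloro ether (Williamson-type acetal formation) should give the bis-MOM ether, which protects the phenols and provides the directing groups for the later metalations.

Step 2
Reactants: 3 1-chloro-3,5-bis(methoxymethoxy)benzene; 4 prenyl bromide
Product: 7 5-chloro-1,3-bis(methoxymethoxy)-2-(3-methylbut-2-enyl)benzene, via aryllithium 5 (not isolated), via arylcopper 6 (not isolated)
Conditions: n-BuLi, THF, −78 to −20 °C; CuBr·SMe2 (1.1 equiv), −78 °C; prenyl bromide, −78 to 0 °C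
Reagents that add atoms: prenyl bromide, CC(C)=CCBr
Why: Directed ortho-metalation should remove the hydrogen held between the two coordinating MOM ethers to give 5 (no ortho halogen, so no LiCl loss), and after transmetalation to arylcopper 6 the copper-mediated allylic substitution on prenyl bromide should deliver the linear prenyl group, since attack at the tertiary allyl terminus by a di-ortho-substituted aryl is sterically disfavoured.

Step 3
Reactants: 7 5-chloro-1,3-bis(methoxymethoxy)-2-(3-methylbut-2-enyl)benzene; 4 prenyl bromide
Product: 10 1-chloro-3,5-bis(methoxymethoxy)-2,4-bis(3-methylbut-2-enyl)benzene, via aryllithium 8 (not isolated), via arylcopper 9 (not isolated)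
Conditions: s-BuLi (1.1 equiv), THF, −78 °C; CuBr·SMe2 (1.1 equiv), −78 °C; prenyl bromide, −78 to 0 °C
Reagents that add atoms: prenyl bromide, CC(C)=CCBr
Why: Directed ortho-metalation at one of the two equivalent ring positions, each acidified cooperatively by chlorine and a MOM ether, should give 8, which is kept at −78 °C so that it does not expel LiCl and is converted into the thermally robust arylcopper 9 before the allylic substitution on prenyl bromide takes place on warming.

Step 4
Reactants: 11 (2-bromoethyl)benzene
Product: 12 2-phenylethylmagnesium bromide (titrated THF solution)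
Conditions: Mg turnings, I2 (cat.), THF, rt to 40 °C, slow addition
Reagents that add atoms: magnesium, [Mg]
Why: Oxidative insertion of magnesium into the primary C–Br bond (Grignard formation) is routine, and slow addition of the bromide should keep Wurtz coupling low.

Step 5
Reactants: 10 1-chloro-3,5-bis(methoxymethoxy)-2,4-bis(3-methylbut-2-enyl)benzene; 12 2-phenylethylmagnesium bromide; 13 methyl chloroformate
Product: 17 methyl 2,4-bis(methoxymethoxy)-3,5-bis(3-methylbut-2-enyl)-6-(2-phenylethyl)benzoate, via aryllithium 14 (not isolated), via aryne 15 (not isolated), via arylmagnesium bromide 16 (not isolated)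
Conditions: s-BuLi (1.05 equiv), THF, −78 °C; PhCH2CH2MgBr (3 equiv), −78 to 40 °C; ClCO2Me (6 equiv), −40 °C to rt
Reagents that add atoms: 2-phenylethylmagnesium bromide, Br[Mg]CCc1ccccc1; methyl chloroformate, COC(=O)Cl
Why: s-BuLi should remove the only ring hydrogen of 10, which lies between chlorine and a MOM ether (directed ortho-metalation), to give 14, stable at −78 °C; on warming with excess 12, LiCl is lost to give the C1≡C6 aryne 15, the alkylmagnesium carbon adds at C6 and leaves magnesium on C1 (16), and methyl chloroformate then acylates C1. The closest known reaction type is the addition of Grignard or organolithium reagents to 3-alkoxyarynes generated from ortho-lithiated haloarenes, with electrophilic capture of the resulting ortho-alkoxy arylmetal. No ring is closed and no stereocentre is formed; the step makes the C6–CH2 and C1–C(=O) bonds in one flask. The selectivity needed is regioselective addition to the unsymmetrical aryne: the σ-withdrawing MOM-oxy group on C2 distorts the aryne so that C6 is the more electrophilic carbon and stabilises the developing carbanion at C1, which should outweigh the steric shielding of C6 by the C5 prenyl group. Ring deprotonation should be preferred over attack at the benzylic/allylic CH2 groups because of the cooperative activation by chlorine and the MOM ether. Having the Grignard reagent in excess when the aryne forms should suppress addition of 14 to the aryne, and the mild heating covers the case that magnesium exchange slows the loss of chloride.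

Step 6
Reactants: 17 methyl 2,4-bis(methoxymethoxy)-3,5-bis(3-methylbut-2-enyl)-6-(2-phenylethyl)benzoate
Product: 18 methyl 2,4-dihydroxy-3,5-bis(3-methylbut-2-enyl)-6-(2-phenylethyl)benzoate
Conditions: HCl (ca. 1 M, from conc. HCl), MeOH, 25–40 °C
Reagents that add atoms: none
Why: Acid-catalysed acetal exchange with methanol should remove both MOM groups as dimethoxymethane, while at this acidity and temperature protonation of the trisubstituted alkenes should be slow enough that chroman formation does not compete, and the methyl ester is unchanged in methanol.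

**Compound list**
1 | 5-chlororesorcinol (5-chlorobenzene-1,3-diol) | Oc1cc(O)cc(Cl)c1 | starting material
2 | chloromethyl methyl ether | COCCl | starting material
3 | 1-chloro-3,5-bis(methoxymethoxy)benzene | COCOc1cc(Cl)cc(OCOC)c1 | intermediate
4 | prenyl bromide (1-bromo-3-methylbut-2-ene) | CC(C)=CCBr | starting material
5 | [4-chloro-2,6-bis(methoxymethoxy)phenyl]lithium | [Li]c1c(OCOC)cc(Cl)cc1OCOC | intermediate
6 | [4-chloro-2,6-bis(methoxymethoxy)phenyl]copper | [Cu]c1c(OCOC)cc(Cl)cc1OCOC | intermediate
7 | 5-chloro-1,3-bis(methoxymethoxy)-2-(3-methylbut-2-enyl)benzene | COCOc1cc(Cl)cc(OCOC)c1CC=C(C)C | intermediate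
8 | [6-chloro-2,4-bis(methoxymethoxy)-3-(3-methylbut-2-enyl)phenyl]lithium | [Li]c1c(Cl)cc(OCOC)c(CC=C(C)C)c1OCOC | intermediate
9 | [6-chloro-2,4-bis(methoxymethoxy)-3-(3-methylbut-2-enyl)phenyl]copper | [Cu]c1c(Cl)cc(OCOC)c(CC=C(C)C)c1OCOC | intermediate
10 | 1-chloro-3,5-bis(methoxymethoxy)-2,4-bis(3-methylbut-2-enyl)benzene | COCOc1cc(Cl)c(CC=C(C)C)c(OCOC)c1CC=C(C)C | intermediate
11 | (2-bromoethyl)benzene | BrCCc1ccccc1 | starting material
12 | 2-phenylethylmagnesium bromide | Br[Mg]CCc1ccccc1 | intermediate
13 | methyl chloroformate | COC(=O)Cl | starting material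
14 | [2-chloro-4,6-bis(methoxymethoxy)-3,5-bis(3-methylbut-2-enyl)phenyl]lithium | [Li]c1c(Cl)c(CC=C(C)C)c(OCOC)c(CC=C(C)C)c1OCOC | intermediate
15 | 3,5-bis(methoxymethoxy)-4,6-bis(3-methylbut-2-enyl)-1,2-didehydrobenzene (aryne) | COCOC1=C(CC=C(C)C)C(OCOC)=C(CC=C(C)C)C#C1 | intermediate
16 | [2,4-bis(methoxymethoxy)-3,5-bis(3-methylbut-2-enyl)-6-(2-phenylethyl)phenyl]magnesium bromide | Br[Mg]c1c(OCOC)c(CC=C(C)C)c(OCOC)c(CC=C(C)C)c1CCc1ccccc1 | intermediate
17 | methyl 2,4-bis(methoxymethoxy)-3,5-bis(3-methylbut-2-enyl)-6-(2-phenylethyl)benzoate | COCOc1c(C(=O)OC)c(CCc2ccccc2)c(CC=C(C)C)c(OCOC)c1CC=C(C)C | intermediate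
18 | methyl 2,4-dihydroxy-3,5-bis(3-methylbut-2-enyl)-6-(2-phenylethyl)benzoate | COC(=O)c1c(O)c(CC=C(C)C)c(O)c(CC=C(C)C)c1CCc1ccccc1 | target

**Step count**
Total steps: 6. Longest linear sequence: 5 (steps 1, 2, 3, 5, 6); step 4 is a one-step side branch.

**Steps most likely to fail**

Step 5. Three processes may go wrong. The aryne may be reduced by β-hydride transfer from the Grignard reagent, with loss of styrene. The nucleophile may add with eroded regioselectivity because C6 is shielded by the C5 prenyl group. Deprotonation at the benzylic/allylic CH2 groups may compete with ring metalation. The fallback avoids the aryne and sets out from 10. Aryllithium 14 is generated as in step 5, kept at −78 °C and quenched there with methyl chloroformate 13, which should give methyl 2-chloro-4,6-bis(methoxymethoxy)-3,5-bis(3-methylbut-2-enyl)benzoate F1. Grignard reagent 12 is transmetalated with ZnBr2 in THF to (2-phenylethyl)zinc bromide F2. A Negishi coupling of F1 with F2 (Pd(OAc)2, RuPhos, THF/NMP, 65 °C) should replace the chlorine, activated by the ortho ester, with the phenethyl group and return to the route at 17.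

Step 3. The ortho-chloro aryllithium 8 may lose LiCl before it has been transferred to copper, giving premature aryne formation and self-condensation, or the prenyl CH2 may be deprotonated laterally. The fallback sets out from 3, reverses the order of the prenylations and reaches the chlorine-flanked position by halogen–magnesium exchange instead of deprotonation. Bromination of 3 with N-bromosuccinimide (MeCN, 0 °C) should occur ortho to chlorine and para to a MOM ether, giving 2-bromo-1-chloro-3,5-bis(methoxymethoxy)benzene F3. Bromine–magnesium exchange (i-PrMgCl·LiCl, THF, 0 °C) should give [2-chloro-4,6-bis(methoxymethoxy)phenyl]magnesium chloride F4, an ortho-chloro arylmagnesium that does not eliminate at this temperature. Allylation of F4 with prenyl bromide 4 (CuBr·SMe2 cat.) should give 1-chloro-3,5-bis(methoxymethoxy)-2-(3-methylbut-2-enyl)benzene F5. Directed ortho-metalation of F5 with n-BuLi between the two MOM ethers should give [4-chloro-2,6-bis(methoxymethoxy)-3-(3-methylbut-2-enyl)phenyl]lithium F6, which carries no ortho halogen. Its allylation with prenyl bromide 4 (CuBr·SMe2 cat.) returns to the route at 10.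

Step 6. A prenyl group may cyclise under acid onto the neighbouring freed phenol (2,2-dimethylchroman formation), or HCl or methanol may add to the trisubstituted alkenes before both acetals are cleaved. The fallback sets out from 17 and exchanges the MOM ethers for silyl ethers without Brønsted acid (TMSOTf, 2,2'-bipyridyl, CH2Cl2, 0 °C to rt). This should give methyl 3,5-bis(3-methylbut-2-enyl)-6-(2-phenylethyl)-2,4-bis(trimethylsilyloxy)benzoate F7, in which no free phenol meets acid. Hydrolysis of the aryl silyl ethers with water at neutral pH returns to the route at 18.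

**Further compounds**
F1 | step 5 | methyl 2-chloro-4,6-bis(methoxymethoxy)-3,5-bis(3-methylbut-2-enyl)benzoate | COC(=O)c1c(Cl)c(CC=C(C)C)c(OCOC)c(CC=C(C)C)c1OCOC
F2 | step 5 | (2-phenylethyl)zinc bromide | Br[Zn]CCc1ccccc1
F3 | step 3 | 2-bromo-1-chloro-3,5-bis(methoxymethoxy)benzene | COCOc1cc(Cl)c(Br)c(OCOC)c1
F4 | step 3 | [2-chloro-4,6-bis(methoxymethoxy)phenyl]magnesium chloride | Cl[Mg]c1c(Cl)cc(OCOC)cc1OCOC
F5 | step 3 | 1-chloro-3,5-bis(methoxymethoxy)-2-(3-methylbut-2-enyl)benzene | COCOc1cc(Cl)c(CC=C(C)C)c(OCOC)c1
F6 | step 3 | [4-chloro-2,6-bis(methoxymethoxy)-3-(3-methylbut-2-enyl)phenyl]lithium | [Li]c1c(OCOC)cc(Cl)c(CC=C(C)C)c1OCOC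
F7 | step 6 | methyl 3,5-bis(3-methylbut-2-enyl)-6-(2-phenylethyl)-2,4-bis(trimethylsilyloxy)benzoate | COC(=O)c1c(O[Si](C)(C)C)c(CC=C(C)C)c(O[Si](C)(C)C)c(CC=C(C)C)c1CCc1ccccc1
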